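**Plan**

1. Retrosynthesis (benzofuran numbering O1, C2, C3, C3a, C4–C7, C7a; ring A = benzene ring, ring B = dihydrofuran ring): the enal CHO goes back to the CH3 of an isopropenyl group, the angelate C–O bond is cut, and the C5 carbinol goes back to an acetyl group.
2. Ring B is then cut at O1–C7a and C2–C3 in one stroke, which leaves 1-[4-fluoro-3-(hydroxymethyl)phenyl]ethanone and methacrolein diacetate.
3. Enabling feature: C2–C3 is an anti-1,2-dioxygenated pair in which C2 is allylic and carries the aryl ether oxygen O1, C3 carries the acetate, and C7a lies para to the C5 acyl carbon. An acetoxy-methallyl unit can therefore be added to the C3 carbonyl carbon, the acetyl group can move from O–C2 to O–C3, and the freed C2 alkoxide can displace fluoride at C7a.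
4. Forward: ring A is bought; ring B forms in step 3 (iridium-catalysed anti-acetoxyallylation, 1,2-acyl shift, SNAr); then ketone reduction, angeloylation, and oxidation of the isopropenyl methyl group to the enal.
5. Stereochemistry: C2 and C3 come from the chiral iridium catalyst (anti relation from a chair transition state, absolute sense from the ligand); the C5 carbinol from Ru–TsDPEN transfer hydrogenation; the (Z)-enoate from angelic acid. The only helpers are the fluoride (lost in step 3) and the C5 acetyl group (reduced in step 4); no protecting group is used.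

Key step: step 3

Assumption: the (R)-SEGPHOS-modified iridium catalyst is taken to add the allyl unit to the aldehyde face that gives the (S)-carbinol at C3 (the face that gives (R)-1-arylbut-3-en-1-ols in simple allylations); if the opposite sense is found, (S)-SEGPHOS is used and nothing else changes.

**Route**

Step 1
Reactants: 1 (5-bromo-2-fluorophenyl)methanol
Product: 3 1-[4-fluoro-3-(hydroxymethyl)phenyl]ethan-1-one, via enol ether 2 (not isolated)
Conditions: tributyl(1-ethoxyvinyl)stannane (1.2 equiv), PdCl2(PPh3)2 (3 mol%), toluene, 100 °C; then 1 M HCl, THF, rt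
Reagents that add atoms: tributyl(1-ethoxyvinyl)stannane CCCC[Sn](CCCC)(CCCC)C(=C)OCC; water O
Why: Stille coupling of the aryl bromide (zerovalent palladium inserts at C–Br, not at C–F) with the 1-ethoxyvinyl stannane, then acid hydrolysis of enol ether 2, is the standard two-stage acetylation of aryl halides and tolerates the free benzylic alcohol.

Step 2
Reactants: 4 methacrolein (2-methylprop-2-enal)
Product: 5 2-methylprop-2-ene-1,1-diyl diacetate
Conditions: Ac2O (1.05 equiv), FeCl3 (0.5 mol%), neat, 0 °C to rt
Reagents that add atoms: acetic anhydride CC(=O)OC(C)=O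
Why: Lewis acid-catalysed addition of acetic anhydride across the aldehyde C=O (acylal formation) is a standard reaction of enals at low temperature, where 1,2-addition is preferred over conjugate addition.

Step 3
Reactants: 3 1-[4-fluoro-3-(hydroxymethyl)phenyl]ethan-1-one; 5 2-methylprop-2-ene-1,1-diyl diacetate
Product: 9 (2R,3S)-5-acetyl-2-(prop-1-en-2-yl)-2,3-dihydro-1-benzofuran-3-yl acetate, via aldehyde 6 (not isolated), via anti adduct 7 (not isolated), via acyl-shifted hydroxy acetate 8 (not isolated)
Conditions: [Ir(cod)Cl]2 (2.5 mol%), (R)-SEGPHOS (5 mol%), 4-chloro-3-nitrobenzoic acid (10 mol%), Cs2CO3 (20 mol%), 5 (1.2 equiv), THF, 90 °C, sealed tube; then Cs2CO3 (2.5 equiv), DMSO, 50 °C, same flask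
Reagents that add atoms: none
Why: Proposed new method: the cyclometallated C,O-benzoate complex of trivalent iridium dehydrogenates the primary benzylic alcohol 3 to aldehyde 6 and uses the hydride to ionise gem-diacetate 5 to an (E)-γ-acetoxy-β-methyl σ-allyl iridium species, which adds to the C3 carbonyl carbon of 6 through a closed chair-like transition state (C2–C3 bond, adduct 7); base then moves the acetyl group from O–C2 to O–C3 through the five-membered cyclic orthoester anion (8), and the freed C2 alkoxide displaces fluoride at C7a by addition–elimination (O1–C7a bond), the para-acetyl group at C5 stabilising the Meisenheimer complex. The closest known reaction type is the iridium-catalysed anti-selective acyloxyallylation of primary alcohols with allylic gem-dicarboxylates by transfer hydrogenation; new are the 2-methyl-substituted donor and the coupling to the acyl shift and the intramolecular SNAr, each of which is by itself an ordinary base-mediated event. Ring B closes by 5-exo-trig SNAr at C7a; no other ring is formed. C2 and C3 are both set in the carbonyl addition, the anti relation by the (E)-allyl geometry in the chair transition state and the absolute sense by the (R)-SEGPHOS ligand on iridium, and since no C–O bond at either carbon is broken afterwards the anti adduct maps onto the 2,3-trans ring. The step needs anti over syn addition, allylation of the transient aldehyde in preference to reduction of the C5 ketone, and O-arylation through the C2 oxygen only: the first rests on the preference of the acetoxy group for the syn position of the π-allyl, the second on the redox-neutral use of the alcohol as the only hydride source, and the third is assured because the C3 alkoxide could only close a four-membered ring, so the acyl shift funnels all material through the C2 alkoxide.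

Step 4
Reactants: 9 (2R,3S)-5-acetyl-2-(prop-1-en-2-yl)-2,3-dihydro-1-benzofuran-3-yl acetate
Product: 10 (2R,3S)-5-[(1R)-1-hydroxyethyl]-2-(prop-1-en-2-yl)-2,3-dihydro-1-benzofuran-3-yl acetate
Conditions: RuCl[(R,R)-TsDPEN](p-cymene) (1 mol%), HCO2H/Et3N (5:2), CH2Cl2, 28 °C
Reagents that add atoms: none
Why: Noyori–Ikariya asymmetric transfer hydrogenation of an aryl methyl ketone, in which the (R,R)-TsDPEN ruthenium hydride delivers hydrogen through the six-membered outer-sphere transition state to the face that gives the (R)-carbinol, as with acetophenone, under catalyst control that is independent of the remote ring stereocentres and leaves the isolated alkene and the acetate untouched.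

Step 5
Reactants: 10 (2R,3S)-5-[(1R)-1-hydroxyethyl]-2-(prop-1-en-2-yl)-2,3-dihydro-1-benzofuran-3-yl acetate; 11 angelic acid ((2Z)-2-methylbut-2-enoic acid)
Product: 13 (1R)-1-[(2R,3S)-3-(acetyloxy)-2-(prop-1-en-2-yl)-2,3-dihydro-1-benzofuran-5-yl]ethyl (2Z)-2-methylbut-2-enoate, via mixed anhydride 12 (not isolated)
Conditions: 11 (1.5 equiv), 2,4,6-trichlorobenzoyl chloride (1.5 equiv), Et3N (3 equiv), toluene, rt; then 10, toluene, 75 °C, no DMAP
Reagents that add atoms: none
Why: Yamaguchi esterification through mixed anhydride 12 without a nucleophilic catalyst acylates the carbinol oxygen with retention at carbon and avoids the conjugate addition–elimination pathway by which acylpyridinium species isomerise angelates to tiglates.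

Step 6
Reactants: 13 (1R)-1-[(2R,3S)-3-(acetyloxy)-2-(prop-1-en-2-yl)-2,3-dihydro-1-benzofuran-5-yl]ethyl (2Z)-2-methylbut-2-enoate
Product: 14 (1R)-1-[(2R,3S)-3-(acetyloxy)-2-(3-hydroxyprop-1-en-2-yl)-2,3-dihydro-1-benzofuran-5-yl]ethyl (2Z)-2-methylbut-2-enoate
Conditions: SeO2 (0.3 equiv), t-BuOOH (3 equiv, in decane), CH2Cl2, rt
Reagents that add atoms: tert-butyl hydroperoxide CC(C)(C)OO (source of the new oxygen atom, relayed by catalytic selenium dioxide O=[Se]=O)
Why: Catalytic SeO2 with t-BuOOH as reoxidant hydroxylates the allylic methyl group of the electron-rich 1,1-disubstituted alkene by ene reaction and [2,3]-sigmatropic shift (CH3 reacts in preference to the tertiary C2–H), while the electron-poor angelate double bond is much less reactive towards the electrophilic selenium reagent.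

Step 7
Reactants: 14 (1R)-1-[(2R,3S)-3-(acetyloxy)-2-(3-hydroxyprop-1-en-2-yl)-2,3-dihydro-1-benzofuran-5-yl]ethyl (2Z)-2-methylbut-2-enoate
Product: 15 (1R)-1-[(2R,3S)-3-(acetyloxy)-2-(3-oxoprop-1-en-2-yl)-2,3-dihydro-1-benzofuran-5-yl]ethyl (2Z)-2-methylbut-2-enoate (target)
Conditions: activated MnO2 (15 equiv), CH2Cl2, rt
Reagents that add atoms: none
Why: Activated MnO2 oxidises the primary allylic alcohol to the α-methylene aldehyde under neutral heterogeneous conditions, which avoid base-induced loss of the C3 acetate from the product.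

**Compound list**

1 | (5-bromo-2-fluorophenyl)methanol | OCc1cc(Br)ccc1F | starting material
2 | [5-(1-ethoxyethenyl)-2-fluorophenyl]methanol | C=C(OCC)c1ccc(F)c(CO)c1 | intermediate
3 | 1-[4-fluoro-3-(hydroxymethyl)phenyl]ethan-1-one | CC(=O)c1ccc(F)c(CO)c1 | intermediate
4 | methacrolein (2-methylprop-2-enal) | CC(=C)C=O | starting material
5 | 2-methylprop-2-ene-1,1-diyl diacetate | CC(=C)C(OC(C)=O)OC(C)=O | intermediate
6 | 5-acetyl-2-fluorobenzaldehyde | CC(=O)c1ccc(F)c(C=O)c1 | intermediate
7 | (1S,2R)-1-(5-acetyl-2-fluorophenyl)-1-hydroxy-3-methylbut-3-en-2-yl acetate | C=C(C)[C@@H](OC(C)=O)[C@@H](O)c1cc(C(C)=O)ccc1F | intermediate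
8 | (1S,2R)-1-(5-acetyl-2-fluorophenyl)-2-hydroxy-3-methylbut-3-en-1-yl acetate | C=C(C)[C@@H](O)[C@@H](OC(C)=O)c1cc(C(C)=O)ccc1F | intermediate
9 | (2R,3S)-5-acetyl-2-(prop-1-en-2-yl)-2,3-dihydro-1-benzofuran-3-yl acetate | C=C(C)[C@H]1Oc2ccc(C(C)=O)cc2[C@@H]1OC(C)=O | intermediate
10 | (2R,3S)-5-[(1R)-1-hydroxyethyl]-2-(prop-1-en-2-yl)-2,3-dihydro-1-benzofuran-3-yl acetate | C=C(C)[C@H]1Oc2ccc([C@@H](C)O)cc2[C@@H]1OC(C)=O | intermediate
11 | angelic acid ((2Z)-2-methylbut-2-enoic acid) | C/C=C(/C)C(=O)O | starting material
12 | (2Z)-2-methylbut-2-enoic 2,4,6-trichlorobenzoic anhydride | C/C=C(/C)C(=O)OC(=O)c1c(Cl)cc(Cl)cc1Cl | intermediate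
13 | (1R)-1-[(2R,3S)-3-(acetyloxy)-2-(prop-1-en-2-yl)-2,3-dihydro-1-benzofuran-5-yl]ethyl (2Z)-2-methylbut-2-enoate | C=C(C)[C@H]1Oc2ccc([C@@H](C)OC(=O)/C(C)=C\C)cc2[C@@H]1OC(C)=O | intermediate
14 | (1R)-1-[(2R,3S)-3-(acetyloxy)-2-(3-hydroxyprop-1-en-2-yl)-2,3-dihydro-1-benzofuran-5-yl]ethyl (2Z)-2-methylbut-2-enoate | C=C(CO)[C@H]1Oc2ccc([C@@H](C)OC(=O)/C(C)=C\C)cc2[C@@H]1OC(C)=O | intermediate
15 | (1R)-1-[(2R,3S)-3-(acetyloxy)-2-(3-oxoprop-1-en-2-yl)-2,3-dihydro-1-benzofuran-5-yl]ethyl (2Z)-2-methylbut-2-enoate | C=C(C=O)[C@H]1Oc2ccc([C@@H](C)OC(=O)/C(C)=C\C)cc2[C@@H]1OC(C)=O | target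

**Step count and risks**

Total step count: 7. Longest linear sequence: 6 steps (1, 3, 4, 5, 6, 7).

Step 3 (new method). What may go wrong:
- slow ionisation of the 2-substituted gem-diacetate;
- erosion of the anti preference, because the 2-methyl group crowds the syn-acetoxy position of the π-allyl;
- transfer hydrogenation of the C5 ketone at the expense of the allyl donor;
- acetyl transfer from surplus 5 to the C2 alkoxide, which blocks ring closure;
- loss of the acetate at the SNAr stage.

Fallback (known chemistry: C–C bond by a chromium reagent, absolute configuration by an enzyme). It sets out from 3 and 4 and comes back at 9. MnO2 in CH2Cl2 oxidises 3 to 5-acetyl-2-fluorobenzaldehyde 6, now isolated. Acetyl bromide adds 1,4 to methacrolein 4 to give 3-bromo-2-methylprop-1-en-1-yl acetate F1. CrCl2 in THF (Nozaki–Hiyama reaction, aldehyde-selective in the presence of the ketone and anti-selective with 3-bromopropenyl esters) joins F1 and 6 to racemic (1S*,2R*)-1-(5-acetyl-2-fluorophenyl)-1-hydroxy-3-methylbut-3-en-2-yl acetate F2. Cs2CO3 in DMSO effects the acyl shift and the 5-exo-trig SNAr to racemic (2R*,3S*)-5-acetyl-2-(prop-1-en-2-yl)-2,3-dihydro-1-benzofuran-3-yl acetate F3. Candida antarctica lipase B in phosphate buffer/MTBE should hydrolyse the (3S) acetate faster (Kazlauskas rule, with the aryl ring as the large group) to 1-[(2R,3S)-3-hydroxy-2-(prop-1-en-2-yl)-2,3-dihydro-1-benzofuran-5-yl]ethan-1-one F4, which is separated from the unreacted (2S,3R) acetate. Ac2O/pyridine then returns 9.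

Step 6. What may go wrong: competing ene oxidation at the angelate methyl groups or at C2–H, acid-promoted ionisation of the electron-rich benzylic ester by selenous acid species, and incomplete or excessive oxidation.

Fallback (electrophilic ene chlorination and Kornblum oxidation in place of the selenium ene oxidation). It sets out from 13 and comes back at 15, bypassing 14. Ca(OCl)2 and solid CO2 in CH2Cl2/H2O at 0 °C generate hypochlorous acid, which chlorinates the isopropenyl methyl group with transposition-free ene selectivity to give (1R)-1-[(2R,3S)-3-(acetyloxy)-2-(3-chloroprop-1-en-2-yl)-2,3-dihydro-1-benzofuran-5-yl]ethyl (2Z)-2-methylbut-2-enoate F5. NaI (cat.), NaHCO3 and DMSO at 50 °C then convert the allylic chloride into the enal 15.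

Step 5. What may go wrong: Z-to-E isomerisation of the activated angeloyl group, and ionisation with loss of configuration at the electron-rich benzylic carbinol on heating.

Fallback (the Z-alkene is built on the ester instead of being carried in). It sets out from 10 and comes back at 13. DCC with catalytic DMAP in CH2Cl2 couples 10 with 2-[bis(2,2,2-trifluoroethoxy)phosphoryl]propanoic acid to give (1R)-1-[(2R,3S)-3-(acetyloxy)-2-(prop-1-en-2-yl)-2,3-dihydro-1-benzofuran-5-yl]ethyl 2-[bis(2,2,2-trifluoroethoxy)phosphoryl]propanoate F6, as a mixture of epimers at the phosphonate carbon. KHMDS and 18-crown-6 in THF at −78 °C followed by acetaldehyde (Still–Gennari olefination, Z-selective) then give 13.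

**Further compounds**

F1 | step 3 | 3-bromo-2-methylprop-1-en-1-yl acetate | CC(=O)OC=C(C)CBr
F2 | step 3 | racemic (1S*,2R*)-1-(5-acetyl-2-fluorophenyl)-1-hydroxy-3-methylbut-3-en-2-yl acetate | C=C(C)[C@@H](OC(C)=O)[C@@H](O)c1cc(C(C)=O)ccc1F.C=C(C)[C@H](OC(C)=O)[C@H](O)c1cc(C(C)=O)ccc1F
F3 | step 3 | racemic (2R*,3S*)-5-acetyl-2-(prop-1-en-2-yl)-2,3-dihydro-1-benzofuran-3-yl acetate | C=C(C)[C@H]1Oc2ccc(C(C)=O)cc2[C@@H]1OC(C)=O.C=C(C)[C@@H]1Oc2ccc(C(C)=O)cc2[C@H]1OC(C)=O
F4 | step 3 | 1-[(2R,3S)-3-hydroxy-2-(prop-1-en-2-yl)-2,3-dihydro-1-benzofuran-5-yl]ethan-1-one | C=C(C)[C@H]1Oc2ccc(C(C)=O)cc2[C@@H]1O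
F5 | step 6 | (1R)-1-[(2R,3S)-3-(acetyloxy)-2-(3-chloroprop-1-en-2-yl)-2,3-dihydro-1-benzofuran-5-yl]ethyl (2Z)-2-methylbut-2-enoate | C=C(CCl)[C@H]1Oc2ccc([C@@H](C)OC(=O)/C(C)=C\C)cc2[C@@H]1OC(C)=O
F6 | step 5 | (1R)-1-[(2R,3S)-3-(acetyloxy)-2-(prop-1-en-2-yl)-2,3-dihydro-1-benzofuran-5-yl]ethyl 2-[bis(2,2,2-trifluoroethoxy)phosphoryl]propanoate | C=C(C)[C@H]1Oc2ccc([C@@H](C)OC(=O)C(C)P(=O)(OCC(F)(F)F)OCC(F)(F)F)cc2[C@@H]1OC(C)=O
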